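**Retrosynthetic overview**

1. Target 14 comes from 13 by one acid operation that removes three MOM ethers and the keto-ketal left on O3.
2. 13 is assembled from three components: aryllithium 11 (from fluoroarene 6), chiral glycolate lactone 7 and aldehyde 8. Three bonds form in one flask: C2–C3 (aldol), C4–C4a (acyl transfer) and O1–C8a (SNAr).
3. Enabling feature: in the pyranone ring C, O1 is bonded to C8a, which lies ortho to C4a carrying the C4 carbonyl, and C3 is an oxygenated, enolisable carbon next to the carbinol C2. A fluorine at C8a therefore first acidifies C4a–H for lithiation and then becomes a leaving group once C4=O is in place, while the lactone serves as enolate donor and then as acyl donor.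
4. Ring order: rings A and B are bought as arenes (1 and 8); ring C is the only ring formed (step 4). Fluoroarene 6 comes from 5-fluororesorcinol 1 by MOM protection and two directed lithiation–prenylations (C6, then C8).

Key step: step 4

**Remarks on the chemistry (assumptions)**

- Flavonoid numbering (O1, C2, C3, C4, C4a, C5–C8, C8a) is used for all intermediates.
- 1, 7 and 8 are taken as catalogue compounds.
- The facial sense of the aldol is derived from the accepted model for this dioxanone (attack anti to the axial 5-methoxy group); on that model the (5S,6S) enantiomer gives the (2R,3R) series.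
- In step 4 the enolate is made with LDA, not LiHMDS, because hexamethyldisilazane would be acidic enough to protonate aryllithium 11.

**Route**

Step 1
Reactants: 1 5-fluorobenzene-1,3-diol
Product: 2 1-fluoro-3,5-bis(methoxymethoxy)benzene
Conditions: NaH, MOMCl, DMF, 0 °C → rt
Reagents that add atoms: chloromethyl methyl ether (MOMCl), COCCl
Why: O-alkylation of both phenoxides (MOM protection); the MOM groups later direct the lithiations and come off with acid.

Step 2
Reactants: 2 1-fluoro-3,5-bis(methoxymethoxy)benzene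
Product: 4 5-fluoro-1,3-bis(methoxymethoxy)-2-(3-methylbut-2-en-1-yl)benzene, via aryllithium 3 (not isolated)
Conditions: n-BuLi, THF, −78 → 0 °C; then CuBr·SMe2 (10 mol %), prenyl bromide, −78 °C → rt
Reagents that add atoms: prenyl bromide (1-bromo-3-methylbut-2-ene), CC(C)=CCBr
Why: directed ortho-metalation at the carbon flanked by both OMOM groups (para to fluorine, so no LiF loss is possible), then copper-catalysed SN2 allylation; this installs the C6 prenyl group.

Step 3
Reactants: 4 5-fluoro-1,3-bis(methoxymethoxy)-2-(3-methylbut-2-en-1-yl)benzene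
Product: 6 1-fluoro-3,5-bis(methoxymethoxy)-2,4-bis(3-methylbut-2-en-1-yl)benzene, via aryllithium 5 (not isolated)
Conditions: s-BuLi, TMEDA, THF, −78 °C; then CuBr·SMe2 (10 mol %), prenyl bromide, −78 → −40 °C
Reagents that add atoms: prenyl bromide (1-bromo-3-methylbut-2-ene), CC(C)=CCBr
Why: directed ortho-metalation at one of the two equivalent C–H positions between F and OMOM, held at −78 °C so the ortho-fluoroaryllithium does not eliminate LiF, then copper-catalysed allylation; this installs the C8 prenyl group.

Step 4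
Reactants: 6 1-fluoro-3,5-bis(methoxymethoxy)-2,4-bis(3-methylbut-2-en-1-yl)benzene, 7 (5S,6S)-5,6-dimethoxy-5,6-dimethyl-1,4-dioxan-2-one, 8 4-(methoxymethoxy)benzaldehyde
Product: 13 (2R,3R)-3-{[(2S)-2-methoxy-3-oxobutan-2-yl]oxy}-5,7-bis(methoxymethoxy)-2-[4-(methoxymethoxy)phenyl]-6,8-bis(3-methylbut-2-en-1-yl)-2,3-dihydro-4H-chromen-4-one, via lithium enolate 9 (not isolated), via lithium aldolate 10 (not isolated), via aryllithium 11 (not isolated), via fluoroketone alkoxide 12 (not isolated)
Conditions: 7, LDA, THF, −78 °C; 8, −78 °C; then 11 (from 6, s-BuLi, TMEDA, THF, −78 °C) by cannula; −78 → 0 °C; AcOH quench at 0 °C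
Reagents that add atoms: none
Why: Proposed new method: a three-component anionic relay, closest to three separately known reactions (the lithium-enolate aldol of this dioxanone, ketone synthesis from an aryllithium and a lactone, and SNAr closure of 2-fluoroaryl ketones to chroman-4-ones) that have not been run in one flask. Enolate 9 adds to 8 through a closed chair transition state (C2–C3); aryllithium 11 then adds to the lactone carbonyl of aldolate 10 and the lactol opens, the released hemiketal arm expelling methoxide, to give ketone 12, whose C2 alkoxide displaces fluoride at C8a by addition–elimination (O1–C8a). The pyranone ring closes in a 6-exo attack on C8a, which becomes electrophilic only after the C4 carbonyl has been installed ortho to it. C3 is set by approach of 8 to the enolate face anti to the axial 5-methoxy group of the dioxanone and C2 by the anti topology that the ring-locked (E)-enolate imposes; ring closure leaves the C–O bonds at C2 and C3 intact, and the 2,3-trans product is also the more stable C3 epimer. The step needs single addition of 11 and cyclisation faster than retro-aldol cleavage: the lactol dianion should persist at −78 °C while 11 is present, the lithium alkoxide in 12 sits six atoms from an ortho-acyl fluoride, and 11 is accessible only because C4a–H lies between F and OMOM. If some 11 loses LiF first, the aryne is polarised by the C5 OMOM group so that the alkoxide still adds at C8a and the aryl anion is acylated at C4a, which gives the same product.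

Step 5
Reactants: 13 (2R,3R)-3-{[(2S)-2-methoxy-3-oxobutan-2-yl]oxy}-5,7-bis(methoxymethoxy)-2-[4-(methoxymethoxy)phenyl]-6,8-bis(3-methylbut-2-en-1-yl)-2,3-dihydro-4H-chromen-4-one
Product: 14 (2R,3R)-3,5,7-trihydroxy-2-(4-hydroxyphenyl)-6,8-bis(3-methylbut-2-en-1-yl)-2,3-dihydro-4H-chromen-4-one (6,8-diprenylaromadendrin)
Conditions: 3 M aq HCl, MeOH, 50 °C
Reagents that add atoms: none
Why: acid-catalysed acetal hydrolysis should remove the three MOM ethers and the mixed keto-ketal on O3 in one operation without touching C2 or C3; dilute HCl in methanol is the usual unmasking of MOM-protected prenylflavonoids.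

**Compound list**

1 | 5-fluorobenzene-1,3-diol (5-fluororesorcinol) | Oc1cc(O)cc(F)c1 | starting material
2 | 1-fluoro-3,5-bis(methoxymethoxy)benzene | COCOc1cc(F)cc(OCOC)c1 | intermediate
3 | [4-fluoro-2,6-bis(methoxymethoxy)phenyl]lithium (not isolated) | [Li]c1c(OCOC)cc(F)cc1OCOC | intermediate
4 | 5-fluoro-1,3-bis(methoxymethoxy)-2-(3-methylbut-2-en-1-yl)benzene | COCOc1cc(F)cc(OCOC)c1CC=C(C)C | intermediate
5 | [6-fluoro-2,4-bis(methoxymethoxy)-3-(3-methylbut-2-en-1-yl)phenyl]lithium (not isolated) | [Li]c1c(F)cc(OCOC)c(CC=C(C)C)c1OCOC | intermediate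
6 | 1-fluoro-3,5-bis(methoxymethoxy)-2,4-bis(3-methylbut-2-en-1-yl)benzene | COCOc1c(CC=C(C)C)c(OCOC)cc(F)c1CC=C(C)C | intermediate
7 | (5S,6S)-5,6-dimethoxy-5,6-dimethyl-1,4-dioxan-2-one | O=C1CO[C@](C)(OC)[C@@](C)(OC)O1 | starting material
8 | 4-(methoxymethoxy)benzaldehyde | COCOc1ccc(C=O)cc1 | starting material
9 | lithium (5S,6S)-5,6-dimethoxy-5,6-dimethyl-5,6-dihydro-1,4-dioxin-2-olate (enolate of 7, not isolated) | [Li+].[O-]C1=CO[C@](C)(OC)[C@@](C)(OC)O1 | intermediate
10 | lithium alkoxide of (3R,5S,6S)-3-{(R)-hydroxy[4-(methoxymethoxy)phenyl]methyl}-5,6-dimethoxy-5,6-dimethyl-1,4-dioxan-2-one (anti aldolate, not isolated) | O=C1[C@@H]([C@H]([O-])c2ccc(OCOC)cc2)O[C@](C)(OC)[C@@](C)(OC)O1.[Li+] | intermediate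
11 | [2-fluoro-4,6-bis(methoxymethoxy)-3,5-bis(3-methylbut-2-en-1-yl)phenyl]lithium (not isolated) | [Li]c1c(F)c(CC=C(C)C)c(OCOC)c(CC=C(C)C)c1OCOC | intermediate
12 | lithium (1R,2R)-3-[2-fluoro-4,6-bis(methoxymethoxy)-3,5-bis(3-methylbut-2-en-1-yl)phenyl]-2-{[(2S)-2-methoxy-3-oxobutan-2-yl]oxy}-1-[4-(methoxymethoxy)phenyl]-3-oxopropan-1-olate (not isolated) | COCOc1c(CC=C(C)C)c(OCOC)c(C(=O)[C@H](O[C@](C)(OC)C(C)=O)[C@H]([O-])c2ccc(OCOC)cc2)c(F)c1CC=C(C)C.[Li+] | intermediate
13 | (2R,3R)-3-{[(2S)-2-methoxy-3-oxobutan-2-yl]oxy}-5,7-bis(methoxymethoxy)-2-[4-(methoxymethoxy)phenyl]-6,8-bis(3-methylbut-2-en-1-yl)-2,3-dihydro-4H-chromen-4-one | CC(C)=CCc1c(OCOC)c(CC=C(C)C)c2c(c1OCOC)C(=O)[C@H](O[C@](C)(OC)C(C)=O)[C@@H](c1ccc(OCOC)cc1)O2 | intermediate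
14 | (2R,3R)-3,5,7-trihydroxy-2-(4-hydroxyphenyl)-6,8-bis(3-methylbut-2-en-1-yl)-2,3-dihydro-4H-chromen-4-one (6,8-diprenylaromadendrin) | CC(C)=CCc1c(O)c(CC=C(C)C)c2c(c1O)C(=O)[C@H](O)[C@@H](c1ccc(O)cc1)O2 | target

**Totals**

Total step count: 5. Longest linear sequence: 5 steps (1 → 2 → 4 → 6 → 13 → 14); 7 and 8 enter at step 4.

**Steps most likely to fail, with fallbacks**

Step 4 (key step). The relay may stall before the ketone exists, because the aryllithium is consumed by proton transfer (from the amine or from the C–H next to the lactone carbonyl) or adds twice. Alternatively, ring closure may be slower than retro-aldol cleavage of the keto-alkoxide, so that configuration at C2/C3 leaks. The fallback runs the same bond set as separate, individually known operations with isolated intermediates; it sets out from 7 and 8 (and later 6) and comes back at 13. Enolate 9 and aldehyde 8 are combined as above, but the mixture is quenched at −78 °C with acetic acid to isolate the anti aldol alcohol (3R,5S,6S)-3-{(R)-hydroxy[4-(methoxymethoxy)phenyl]methyl}-5,6-dimethoxy-5,6-dimethyl-1,4-dioxan-2-one F1. TESCl and imidazole in DMF convert it into the silyl ether (3R,5S,6S)-5,6-dimethoxy-3-{(R)-[4-(methoxymethoxy)phenyl](triethylsilyloxy)methyl}-5,6-dimethyl-1,4-dioxan-2-one F2. Amine-free aryllithium 11 (from 6, s-BuLi, TMEDA, THF, −78 °C) is added to F2 at −78 °C, and aqueous NH4Cl work-up should give the open ketone (2R,3R)-1-[2-fluoro-4,6-bis(methoxymethoxy)-3,5-bis(3-methylbut-2-en-1-yl)phenyl]-2-{[(2S)-2-methoxy-3-oxobutan-2-yl]oxy}-3-[4-(methoxymethoxy)phenyl]-3-(triethylsilyloxy)propan-1-one F3. TBAF in THF at 0 °C then frees the C2 alkoxide only when the ortho-acyl fluoride is already in place, and SNAr closure returns 13. Any C2/C3 stereoisomers formed still carry the (S)-ketal and are therefore diastereomers that can be separated at this stage.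

Step 3. The ortho-fluoroaryllithium 5 may lose LiF before it is alkylated, because allylation at −78 °C can be slow, which would give aryne-derived by-products instead of 6. The fallback separates the fast trapping from the C–C bond formation; it sets out from 4 (through 5) and comes back at 6. Aryllithium 5 is quenched at −78 °C with iodine, which reacts at once, to give 1-fluoro-2-iodo-3,5-bis(methoxymethoxy)-4-(3-methylbut-2-en-1-yl)benzene F4. Iodine–magnesium exchange with i-PrMgCl·LiCl in THF at −40 °C gives [6-fluoro-2,4-bis(methoxymethoxy)-3-(3-methylbut-2-en-1-yl)phenyl]magnesium chloride F5, which should not eliminate fluoride at that temperature. CuBr·SMe2 (catalytic) and prenyl bromide then give 6.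

Step 5. The freed phenols may add to the prenyl double bonds under acid (chroman formation), or the α-keto ketal may hydrolyse incompletely at the acid strength the prenyl groups tolerate. The fallback replaces hydrolysis by two non-hydrolytic operations; it sets out from 13 and comes back at 14. ZnBr2 and n-PrSH in CH2Cl2 at 0 °C transfer the three MOM groups to sulfur and should give (2R,3R)-5,7-dihydroxy-2-(4-hydroxyphenyl)-3-{[(2S)-2-methoxy-3-oxobutan-2-yl]oxy}-6,8-bis(3-methylbut-2-en-1-yl)-2,3-dihydro-4H-chromen-4-one F6. o-Phenylenediamine with catalytic AcOH in EtOH at 40 °C then condenses with the ketone of the tether and closes onto its ketal carbon, so that quinoxaline formation releases the C3 hydroxyl and gives 14.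

**Further compounds**

F1 | step 4 | (3R,5S,6S)-3-{(R)-hydroxy[4-(methoxymethoxy)phenyl]methyl}-5,6-dimethoxy-5,6-dimethyl-1,4-dioxan-2-one | O=C1[C@@H]([C@H](O)c2ccc(OCOC)cc2)O[C@](C)(OC)[C@@](C)(OC)O1
F2 | step 4 | (3R,5S,6S)-5,6-dimethoxy-3-{(R)-[4-(methoxymethoxy)phenyl](triethylsilyloxy)methyl}-5,6-dimethyl-1,4-dioxan-2-one | O=C1[C@@H]([C@H](O[Si](CC)(CC)CC)c2ccc(OCOC)cc2)O[C@](C)(OC)[C@@](C)(OC)O1
F3 | step 4 | (2R,3R)-1-[2-fluoro-4,6-bis(methoxymethoxy)-3,5-bis(3-methylbut-2-en-1-yl)phenyl]-2-{[(2S)-2-methoxy-3-oxobutan-2-yl]oxy}-3-[4-(methoxymethoxy)phenyl]-3-(triethylsilyloxy)propan-1-one | COCOc1c(CC=C(C)C)c(OCOC)c(C(=O)[C@H](O[C@](C)(OC)C(C)=O)[C@H](O[Si](CC)(CC)CC)c2ccc(OCOC)cc2)c(F)c1CC=C(C)C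
F4 | step 3 | 1-fluoro-2-iodo-3,5-bis(methoxymethoxy)-4-(3-methylbut-2-en-1-yl)benzene | COCOc1c(CC=C(C)C)c(OCOC)cc(F)c1I
F5 | step 3 | [6-fluoro-2,4-bis(methoxymethoxy)-3-(3-methylbut-2-en-1-yl)phenyl]magnesium chloride | COCOc1c(CC=C(C)C)c(OCOC)cc(F)c1[Mg]Cl
F6 | step 5 | (2R,3R)-5,7-dihydroxy-2-(4-hydroxyphenyl)-3-{[(2S)-2-methoxy-3-oxobutan-2-yl]oxy}-6,8-bis(3-methylbut-2-en-1-yl)-2,3-dihydro-4H-chromen-4-one | CC(C)=CCc1c(O)c(CC=C(C)C)c2c(c1O)C(=O)[C@H](O[C@](C)(OC)C(C)=O)[C@@H](c1ccc(O)cc1)O2
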